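The target is not what we expect to collect here: in the spring run it read 0.7% at 2.50 min, under the scatter of 1 percentage point. The midnight and spring runs mainly show substrate turning into intermediate A, and in the spring run that change slows towards a balance.

| flask | substrate | reagent | temperature | remark | time |
|---|---|---|---|---|---|
| midnight | 1 M | 2.8 M | 10 °C | run made earlier |  |
| spring | 1 M | 2.8 M | 29 °C | run made earlier |  |
| Saturday's | 1.0 M | 2.00 M | 33 °C |  | 3.0 min |
| Tuesday's | 1.0 M | 2.00 M | 25 °C |  | 3.0 min |

| run | time / min | intermediate A / % | intermediate B / % | substrate / % | target / % |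
|---|---|---|---|---|---|
| midnight | 1.33 | 16.0 | 0 | 86.0 | 0 |
| midnight | 3.00 | 24.9 | 0 | 74.8 | 0.1 |
| midnight | 4.00 | 30.1 | 0 | 71.3 | 0.6 |
| midnight | 5.00 | 33.3 | 0 | 66.6 | 0 |
| spring | 0.667 | 43.7 | 0.8 | 56.5 | 0.7 |
| spring | 1.33 | 58.1 | 1.3 | 39.1 | 1.4 |
| spring | 2.00 | 63.7 | 2.2 | 31.3 | 0 |
| spring | 2.50 | 66.2 | 2.6 | 29.9 | 0.7 |

(readings scatter by 1 percentage point)

1. which of these there is most of at the end, counted by the substrate in it, Saturday's (target / intermediate B / substrate / intermediate A)
2. which of these there is most of at the end, counted by the substrate in it, Tuesday's (target / intermediate B / substrate / intermediate A)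
3. how much there is at the end of the one of these that leads, in percent of the substrate charged: Saturday's
4. how much there is at the end of the one of these that leads, in percent of the substrate charged: Tuesday's

For whoever takes over, we reckon from both ends. At the far end, we take the last spring reading as the balance: it reads a ratio K of intermediate A to substrate of 2.21, so we put intermediate A near 68.9% of what the two share. At the near end, the first midnight reading gives a rough forward constant of 0.113 min⁻¹, with the way back neglected. The first spring reading, set against that balance, gives a settling rate λ of 1.50 min⁻¹ and a forward constant of 1.03 min⁻¹. Joined, the two constants give an activation energy of 82.6 kJ mol⁻¹.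

The midnight run was still climbing at its last reading, so it gives no ratio, and we hold K for both flasks. Both runs charged 2.8 M of reagent, so they show nothing of its effect, and we leave it out. Both choices are our guesses.

By our reckoning, Tuesday's then has λ of 0.963 min⁻¹ and 0.720 min for τ, the settling half-time (relaxation half-life), the time that halves the gap to balance. Saturday's has 0.301 min. At 3.0 min, Tuesday's has run 4.17 half-times, so we expect intermediate A to lead near 65.0%, and near 68.8% in Saturday's, less a slow leak to intermediate B. Do not stop Tuesday's early.

The forecast gives intermediate A at 62% in Saturday's and intermediate A at 50% in Tuesday's, “barely ahead of substrate”, both lower than our figures.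

Saturday's holds 67.4% of intermediate A against 22.3% of substrate, and Tuesday's holds 61.9% against 34.1%.

    intermediate B → target (k = 0.00311 s⁻¹, Ea = 91.0 kJ mol⁻¹)
    substrate ⇌ intermediate A (K = 2.25, k = 0.0109 s⁻¹, Ea = 83.0 kJ mol⁻¹, ΔH = 31.0 kJ mol⁻¹)
    intermediate A ⇌ intermediate B (K = 0.323, k = 5.50 × 10⁻⁴ s⁻¹, Ea = 84.0 kJ mol⁻¹, ΔH = −68.0 kJ mol⁻¹)
    reagent + intermediate C ⇌ intermediate D (K = 11.2 M⁻¹, k = 0.0104 M⁻¹ s⁻¹, Ea = 68.0 kJ mol⁻¹, ΔH = −49.0 kJ mol⁻¹)
    reagent + intermediate B → intermediate C (k = 0.00115 M⁻¹ s⁻¹, Ea = 68.0 kJ mol⁻¹)
    reagent + intermediate C → side product (k = 0.00403 M⁻¹ s⁻¹, Ea = 63.0 kJ mol⁻¹)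
    (constants at 25 °C)

Read Tuesday's flask at 50 s instead: that is 1.16 half-times, so τ puts intermediate A at 38.0%. That neighbour flask holds 37.2% of intermediate A, and substrate leads it with 62.2%.

The data come from a simulation with made-up constants; the scatter is artificial.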